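**Plan** (eudesmane numbering: ring A = C1–C5, C10; ring B = C5–C10; target = 4α-OH, 4β-CH3, 5α-H, 7α-acrylic acid, 9α-acyloxy, 10β-CH3, 3'R)
1. Retrosynthetic cuts, in order: the C9–O acyl bond and the C12 oxidation level; C7–C11 (1,4-addition to a C9 enone); C8 is excised from ring B, leaving a cyclopentanone with a C7–C9 bond; C4–O/C5–H (hydration of C4=C5); C4=C5 and C1–C10 (aldol condensation, Michael addition).
2. Forward: ring A is annulated onto 2-methylcyclopentane-1,3-dione, whose five-membered ring (C5, C6, C7, C9, C10) then grows into ring B by insertion of C8 through a silyloxycyclopropane that is opened oxidatively (strain release).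
3. Enabling feature: in ring B the only oxygenated carbon, C9, lies between quaternary C10 and C8, and the only branch, C7, is 1,3 to it. A C9 cyclopentanone therefore enolises only towards C7, the C7–C9 cyclopropane bond is the one that breaks, and the C9 enone formed presents C7 as its β-carbon.
4. Stereochemistry: C10 from the L-phenylalanine-mediated aldol desymmetrisation; C4 and C5 together from α-face hydroboration anti to the C10 methyl; C7 from axial cuprate attack on the trans-fused enone; C9 from equatorial hydride delivery enforced by the axial C7 group; C3' from purchased acid.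

Key step: step 9

Assumption: (3R)-3-methylpentanoic acid 17 is taken as a purchasable enantiopure building block, so its stereocentre enters intact at the esterification.

**Step 1**
Reactants: 1 2-methylcyclopentane-1,3-dione; 2 pent-1-en-3-one
Product: 3 2-methyl-2-(3-oxopentyl)cyclopentane-1,3-dione
Conditions: H2O, AcOH (cat.), 70 °C
Reagents that add atoms: none
Why: Michael addition of the acidic 1,3-dione to the vinyl ketone in water is the standard entry to Hajos–Parrish triketones and creates no stereocentre.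

**Step 2**
Reactants: 3 2-methyl-2-(3-oxopentyl)cyclopentane-1,3-dione
Product: 4 (7aS)-4,7a-dimethyl-2,3,7,7a-tetrahydro-1H-indene-1,5(6H)-dione
Conditions: L-phenylalanine (1 equiv), (1S)-(+)-10-camphorsulfonic acid (0.5 equiv), DMF, 30 → 70 °C
Reagents that add atoms: none
Why: Hajos–Parrish aldol condensation, in which the enamine of the side-chain ketone attacks one of the two enantiotopic ring carbonyls (C5) through its ethyl carbon (C4), so that the L-amino acid sets quaternary C10 as S before dehydration to the C4=C5 enone.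

**Step 3**
Reactants: 4 (7aS)-4,7a-dimethyl-2,3,7,7a-tetrahydro-1H-indene-1,5(6H)-dione
Product: 5 (7a'S)-4',7a'-dimethyl-2',3',7',7a'-tetrahydrospiro[1,3-dithiolane-2,5'-inden]-1'(6'H)-one
Conditions: HSCH2CH2SH (1.05 equiv), BF3·OEt2 (0.3 equiv), AcOH, rt
Reagents that add atoms: ethane-1,2-dithiol SCCS
Why: acid-catalysed dithioketalisation should be chemoselective for the conjugated C3 carbonyl because the cyclopentanone carbonyl next to quaternary C10 is neopentylic and slow, and the C4=C5 bond does not migrate in thioketals.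

**Step 4**
Reactants: 5 (7a'S)-4',7a'-dimethyl-2',3',7',7a'-tetrahydrospiro[1,3-dithiolane-2,5'-inden]-1'(6'H)-one
Product: 6 (7aS)-4,7a-dimethyl-2,3,5,6,7,7a-hexahydro-1H-inden-1-one
Conditions: Raney nickel (Ni, deactivated in acetone), EtOH, reflux
Reagents that add atoms: none
Why: Mozingo desulfurisation replaces both C–S bonds at C3 by C–H and should leave the tetrasubstituted C4=C5 bond and C10 untouched.

**Step 5**
Reactants: 6 (7aS)-4,7a-dimethyl-2,3,5,6,7,7a-hexahydro-1H-inden-1-one
Product: 8 (1S,3aR,4R,7aS)-4,7a-dimethyloctahydro-1H-indene-1,4-diol, via alkylborane 7 (not isolated)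
Conditions: BH3·THF (3.5 equiv), THF, 0 °C → rt; then NaOH, H2O2, 0 → 40 °C
Reagents that add atoms: hydrogen peroxide OO
Why: hydroboration–oxidation, in which borane adds syn to C4=C5 from the α face anti to the angular C10 methyl with boron on the less hindered C4 (C5 is neopentylic), so that oxidation with retention sets 4α-OH/4β-CH3 and the trans ring fusion (H-5α) together, while the C9 ketone is reduced in passing to a carbinol whose configuration (drawn β) is irrelevant.

**Step 6**
Reactants: 8 (1S,3aR,4R,7aS)-4,7a-dimethyloctahydro-1H-indene-1,4-diol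
Product: 9 (3aR,4R,7aS)-4-hydroxy-4,7a-dimethyloctahydro-1H-inden-1-one
Conditions: Dess–Martin periodinane (1.3 equiv), NaHCO3, CH2Cl2, rt
Reagents that add atoms: none
Why: Dess–Martin oxidation can only affect the secondary C9 carbinol, since the tertiary C4 alcohol has no carbinol hydrogen and no centre next to C9 is epimerisable.

**Step 7**
Reactants: 9 (3aR,4R,7aS)-4-hydroxy-4,7a-dimethyloctahydro-1H-inden-1-one
Product: 10 (3aS,7R,7aR)-3a,7-dimethyl-3,7-bis(triethylsilyloxy)-3a,4,5,6,7,7a-hexahydro-1H-indene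
Conditions: Et3SiOTf (2.5 equiv), Et3N (4 equiv), CH2Cl2, 0 °C → rt
Reagents that add atoms: triethylsilyl trifluoromethanesulfonate CC[Si](CC)(CC)OS(=O)(=O)C(F)(F)F
Why: soft enolisation gives a single silyl enol ether because C9 can enolise only towards C7 (C10 is quaternary), and the tertiary alcohol is silylated in the same operation as its protecting group.

**Step 8**
Reactants: 10 (3aS,7R,7aR)-3a,7-dimethyl-3,7-bis(triethylsilyloxy)-3a,4,5,6,7,7a-hexahydro-1H-indene
Product: 11 silyloxycyclopropane (10 with CH2 = C8 bridged across C7–C9 on the α face)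
Conditions: Et2Zn (2.5 equiv), CH2I2 (5 equiv), CH2Cl2, 0 °C → rt
Reagents that add atoms: diiodomethane ICI
Why: Simmons–Smith cyclopropanation (Furukawa conditions) of the electron-rich silyl enol ether should deliver C8 to C7=C9 from the α face anti to the C10 methyl, and the two cyclopropane stereocentres are transient.

**Step 9**
Reactants: 11 silyloxycyclopropane
Product: 13 (4aR,5R,8aS)-5,8a-dimethyl-5-(triethylsilyloxy)-4a,5,6,7,8,8a-hexahydronaphthalen-1(4H)-one, via chloro ketone 12 (not isolated)
Conditions: FeCl3 (2.5 equiv), pyridine (1 equiv), DMF, 0 °C → rt; extraction; then NaOAc, MeOH, reflux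
Reagents that add atoms: none
Why: Trivalent iron oxidises the silyloxycyclopropane by single-electron transfer, the silyl group leaves as Et3SiCl, and the cyclopropyloxy radical undergoes β-scission of the C7–C9 bond shared by the three- and five-membered rings, which releases the cyclopropane strain, places C8 between C9 and C7 in a cyclohexanone, and leaves a secondary C7 radical that takes chlorine from a second FeCl3. Acetate then eliminates HCl (E1cB) to give C7=C8 conjugated with C9=O. The closest known reaction is the Ito–Saegusa one-carbon ring expansion of 1-silyloxybicyclo[n.1.0]alkanes to 2-cycloalkenones. No ring is closed here: ring B arises by opening the zero-atom bridge of the bicyclo[3.1.0]hexane, and no lasting stereocentre is formed, since C7–Cl is lost and C4, C5 and C10 are not touched. The step needs scission of the internal C7–C9 bond and not the external C8–C9 bond, which the secondary ring radical (against a primary one) should secure, and a single enone regioisomer, which quaternary C10 guarantees. The tertiary triethylsilyl ether is expected to survive FeCl3 in DMF at low temperature.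

**Step 10**
Reactants: 13 (4aR,5R,8aS)-5,8a-dimethyl-5-(triethylsilyloxy)-4a,5,6,7,8,8a-hexahydronaphthalen-1(4H)-one; 14 isopropenylmagnesium bromide
Product: 15 (3R,4aR,5R,8aS)-5,8a-dimethyl-3-(prop-1-en-2-yl)-5-(triethylsilyloxy)octahydronaphthalen-1(2H)-one
Conditions: 14 (2 equiv), CuBr·SMe2 (0.2 equiv), THF, −78 → −30 °C; aq. NH4Cl
Reagents that add atoms: none
Why: copper-catalysed 1,4-addition, in which the alkenyl group attacks C7 of the trans-fused enone axially from the α face (antiparallel attack leading to a chair enolate, the β face being screened by the axial C10 methyl), which should set 7α, trans to the C10 methyl.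

**Step 11**
Reactants: 15 (3R,4aR,5R,8aS)-5,8a-dimethyl-3-(prop-1-en-2-yl)-5-(triethylsilyloxy)octahydronaphthalen-1(2H)-one
Product: 16 (1R,3R,4aR,5R,8aS)-5,8a-dimethyl-3-(prop-1-en-2-yl)-5-(triethylsilyloxy)decahydronaphthalen-1-ol
Conditions: Li[HB(s-Bu)3] (L-Selectride, 1.5 equiv), THF, −78 °C; then NaOH, H2O2
Reagents that add atoms: none
Why: the bulky trialkylborohydride should attack the C9 carbonyl along the equatorial β trajectory because the axial α trajectory is blocked by the syn-axial C7 isopropenyl group, giving the axial 9α-alcohol.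

**Step 12**
Reactants: 16 (1R,3R,4aR,5R,8aS)-5,8a-dimethyl-3-(prop-1-en-2-yl)-5-(triethylsilyloxy)decahydronaphthalen-1-ol; 17 (3R)-3-methylpentanoic acid
Product: 18 (1R,3R,4aR,5R,8aS)-5,8a-dimethyl-3-(prop-1-en-2-yl)-5-(triethylsilyloxy)decahydronaphthalen-1-yl (3R)-3-methylpentanoate
Conditions: 17 (2 equiv), EDC·HCl (2.5 equiv), DMAP (1 equiv), CH2Cl2, rt → 40 °C
Reagents that add atoms: none
Why: Steglich esterification acylates the only free hydroxyl with retention at C9, and the β-stereocentre of the acid cannot epimerise.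

**Step 13**
Reactants: 18 (1R,3R,4aR,5R,8aS)-5,8a-dimethyl-3-(prop-1-en-2-yl)-5-(triethylsilyloxy)decahydronaphthalen-1-yl (3R)-3-methylpentanoate
Product: 19 (1R,3R,4aR,5R,8aS)-3-(3-hydroxyprop-1-en-2-yl)-5,8a-dimethyl-5-(triethylsilyloxy)decahydronaphthalen-1-yl (3R)-3-methylpentanoate
Conditions: SeO2 (0.5 equiv), t-BuOOH (3 equiv), CH2Cl2, rt
Reagents that add atoms: selenium dioxide O=[Se]=O; tert-butyl hydroperoxide CC(C)(C)OO
Why: SeO2 allylic oxidation (ene reaction then [2,3]-sigmatropic shift) of the 1,1-disubstituted alkene should take a methyl hydrogen in preference to the hindered C7 methine and return the double bond to the terminal position without touching a stereocentre.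

**Step 14**
Reactants: 19 (1R,3R,4aR,5R,8aS)-3-(3-hydroxyprop-1-en-2-yl)-5,8a-dimethyl-5-(triethylsilyloxy)decahydronaphthalen-1-yl (3R)-3-methylpentanoate
Product: 21 2-[(2R,4R,4aS,8R,8aR)-4a,8-dimethyl-4-{[(3R)-3-methylpentanoyl]oxy}-8-(triethylsilyloxy)decahydronaphthalen-2-yl]prop-2-enoic acid, via enal 20 (not isolated)
Conditions: MnO2 (20 equiv), CH2Cl2, rt; filtration; then NaClO2, NaH2PO4, 2-methylbut-2-ene, t-BuOH/H2O, 0 °C → rt
Reagents that add atoms: sodium chlorite [Na+].[O-]Cl=O
Why: MnO2 oxidises the allylic alcohol to the enal and Pinnick oxidation with an alkene scavenger converts it into the acrylic acid without affecting the ester, the silyl ether or the methylene group.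

**Step 15**
Reactants: 21 2-[(2R,4R,4aS,8R,8aR)-4a,8-dimethyl-4-{[(3R)-3-methylpentanoyl]oxy}-8-(triethylsilyloxy)decahydronaphthalen-2-yl]prop-2-enoic acid
Product: 22 2-[(2R,4R,4aS,8R,8aR)-8-hydroxy-4a,8-dimethyl-4-{[(3R)-3-methylpentanoyl]oxy}decahydronaphthalen-2-yl]prop-2-enoic acid
Conditions: HF·pyridine, THF, 0 °C → rt
Reagents that add atoms: none
Why: fluoride-mediated cleavage of the tertiary triethylsilyl ether should leave the ester, the acrylic acid and all stereocentres intact.

**Compound list**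
1 | 2-methylcyclopentane-1,3-dione | CC1C(=O)CCC1=O | starting material
2 | pent-1-en-3-one (ethyl vinyl ketone) | C=CC(=O)CC | starting material
3 | 2-methyl-2-(3-oxopentyl)cyclopentane-1,3-dione | CCC(=O)CCC1(C)C(=O)CCC1=O | intermediate
4 | (7aS)-4,7a-dimethyl-2,3,7,7a-tetrahydro-1H-indene-1,5(6H)-dione | C[C@]12CCC(=O)C(C)=C1CCC2=O | intermediate
5 | (7a'S)-4',7a'-dimethyl-2',3',7',7a'-tetrahydrospiro[1,3-dithiolane-2,5'-inden]-1'(6'H)-one | C[C@]12CCC3(SCCS3)C(C)=C1CCC2=O | intermediate
6 | (7aS)-4,7a-dimethyl-2,3,5,6,7,7a-hexahydro-1H-inden-1-one | C[C@]12CCCC(C)=C1CCC2=O | intermediate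
7 | alkylborane: trans-hydrindane with BH2 on C4 (α face), H-5α and O-boryl at C9 (β) | [BH2]O[C@H]1CC[C@@H]2[C@]1(C)CCC[C@@]2(C)[BH2] | intermediate (not isolated)
8 | (1S,3aR,4R,7aS)-4,7a-dimethyloctahydro-1H-indene-1,4-diol | O[C@H]1CC[C@@H]2[C@]1(C)CCC[C@@]2(C)O | intermediate
9 | (3aR,4R,7aS)-4-hydroxy-4,7a-dimethyloctahydro-1H-inden-1-one | O=C1CC[C@@H]2[C@]1(C)CCC[C@@]2(C)O | intermediate
10 | (3aS,7R,7aR)-3a,7-dimethyl-3,7-bis(triethylsilyloxy)-3a,4,5,6,7,7a-hexahydro-1H-indene | CC[Si](CC)(CC)OC1=CC[C@@H]2[C@]1(C)CCC[C@@]2(C)O[Si](CC)(CC)CC | intermediate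
11 | silyloxycyclopropane: 10 with CH2 (C8) bridged across C7–C9 on the α face, OSiEt3 at C9 β, H-7 β | CC[Si](CC)(CC)O[C@@]12C[C@@H]1C[C@@H]3[C@]2(C)CCC[C@@]3(C)O[Si](CC)(CC)CC | intermediate
12 | (4aR,5R,8aS)-3-chloro-5,8a-dimethyl-5-(triethylsilyloxy)octahydronaphthalen-1(2H)-one (C3 epimers) | O=C1CC(Cl)C[C@@H]2[C@]1(C)CCC[C@@]2(C)O[Si](CC)(CC)CC | intermediate (not isolated)
13 | (4aR,5R,8aS)-5,8a-dimethyl-5-(triethylsilyloxy)-4a,5,6,7,8,8a-hexahydronaphthalen-1(4H)-one | O=C1C=CC[C@@H]2[C@]1(C)CCC[C@@]2(C)O[Si](CC)(CC)CC | intermediate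
14 | isopropenylmagnesium bromide | CC(=C)[Mg]Br | starting material
15 | (3R,4aR,5R,8aS)-5,8a-dimethyl-3-(prop-1-en-2-yl)-5-(triethylsilyloxy)octahydronaphthalen-1(2H)-one | CC(=C)[C@@H]1C[C@@H]2[C@](C)(CCC[C@@]2(C)O[Si](CC)(CC)CC)C(=O)C1 | intermediate
16 | (1R,3R,4aR,5R,8aS)-5,8a-dimethyl-3-(prop-1-en-2-yl)-5-(triethylsilyloxy)decahydronaphthalen-1-ol | CC(=C)[C@@H]1C[C@@H]2[C@](C)(CCC[C@@]2(C)O[Si](CC)(CC)CC)[C@H](O)C1 | intermediate
17 | (3R)-3-methylpentanoic acid | CC[C@@H](C)CC(=O)O | starting material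
18 | (1R,3R,4aR,5R,8aS)-5,8a-dimethyl-3-(prop-1-en-2-yl)-5-(triethylsilyloxy)decahydronaphthalen-1-yl (3R)-3-methylpentanoate | CC(=C)[C@@H]1C[C@@H]2[C@](C)(CCC[C@@]2(C)O[Si](CC)(CC)CC)[C@H](OC(=O)C[C@H](C)CC)C1 | intermediate
19 | (1R,3R,4aR,5R,8aS)-3-(3-hydroxyprop-1-en-2-yl)-5,8a-dimethyl-5-(triethylsilyloxy)decahydronaphthalen-1-yl (3R)-3-methylpentanoate | OCC(=C)[C@@H]1C[C@@H]2[C@](C)(CCC[C@@]2(C)O[Si](CC)(CC)CC)[C@H](OC(=O)C[C@H](C)CC)C1 | intermediate
20 | (1R,3R,4aR,5R,8aS)-5,8a-dimethyl-3-(3-oxoprop-1-en-2-yl)-5-(triethylsilyloxy)decahydronaphthalen-1-yl (3R)-3-methylpentanoate | O=CC(=C)[C@@H]1C[C@@H]2[C@](C)(CCC[C@@]2(C)O[Si](CC)(CC)CC)[C@H](OC(=O)C[C@H](C)CC)C1 | intermediate (not isolated)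
21 | 2-[(2R,4R,4aS,8R,8aR)-4a,8-dimethyl-4-{[(3R)-3-methylpentanoyl]oxy}-8-(triethylsilyloxy)decahydronaphthalen-2-yl]prop-2-enoic acid | OC(=O)C(=C)[C@@H]1C[C@@H]2[C@](C)(CCC[C@@]2(C)O[Si](CC)(CC)CC)[C@H](OC(=O)C[C@H](C)CC)C1 | intermediate
22 | 2-[(2R,4R,4aS,8R,8aR)-8-hydroxy-4a,8-dimethyl-4-{[(3R)-3-methylpentanoyl]oxy}decahydronaphthalen-2-yl]prop-2-enoic acid | C=C(C(=O)O)[C@@H]1C[C@@H]2[C@](C)(CCC[C@@]2(C)O)[C@H](OC(=O)C[C@H](C)CC)C1 | target

**Totals**
Total step count: 15. Longest linear sequence: 15 steps (from 1 and 2; compounds 14 and 17 are purchased).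

**Steps most likely to fail**

Step 9. The oxidative opening may break the external C8–C9 bond, or the cyclopropane may open by protodesilylation to a C7-methyl cyclopentanone, so that no ring enlargement occurs; the C4 silyl ether may also be lost. The fallback sets out from 9 and returns at 13. Silylation (Et3SiOTf, 2,6-lutidine) would give (3aR,4R,7aS)-4,7a-dimethyl-4-(triethylsilyloxy)octahydro-1H-inden-1-one F1. Diazoalkane homologation with trimethylsilyldiazomethane and AlMe3 in CH2Cl2 at −78 → −20 °C, in which the less substituted C7 methylene migrates, followed by protodesilylation on work-up, would give (4aR,5R,8aS)-5,8a-dimethyl-5-(triethylsilyloxy)octahydronaphthalen-1(2H)-one F2. Dehydrogenation with 2-iodoxybenzoic acid in DMSO at 70 °C, which can only occur towards C8, would return enone 13.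

Step 5. Hydroboration of the hindered tetrasubstituted alkene may be slow, may place boron on C5 or on the β face, or the tertiary borane may migrate on warming.

Step 13. The selenium oxidation may stall on the hindered axial isopropenyl group, attack the C7 methine, over-oxidise, or cleave the silyl ether under the acidic conditions. The fallback sets out from 18 and returns at 20. Ene-type allylic chlorination (Ca(OCl)2, solid CO2, CH2Cl2/H2O, 0 °C) would give (1R,3R,4aR,5R,8aS)-3-(3-chloroprop-1-en-2-yl)-5,8a-dimethyl-5-(triethylsilyloxy)decahydronaphthalen-1-yl (3R)-3-methylpentanoate F3. Kornblum-type oxidation with N-methylmorpholine N-oxide in MeCN (NaHCO3 work-up) would give enal 20, which enters the chlorite stage of step 14.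

**Further compounds**
F1 | step 9 | (3aR,4R,7aS)-4,7a-dimethyl-4-(triethylsilyloxy)octahydro-1H-inden-1-one | O=C1CC[C@@H]2[C@]1(C)CCC[C@@]2(C)O[Si](CC)(CC)CC
F2 | step 9 | (4aR,5R,8aS)-5,8a-dimethyl-5-(triethylsilyloxy)octahydronaphthalen-1(2H)-one | O=C1CCC[C@@H]2[C@]1(C)CCC[C@@]2(C)O[Si](CC)(CC)CC
F3 | step 13 | (1R,3R,4aR,5R,8aS)-3-(3-chloroprop-1-en-2-yl)-5,8a-dimethyl-5-(triethylsilyloxy)decahydronaphthalen-1-yl (3R)-3-methylpentanoate | ClCC(=C)[C@@H]1C[C@@H]2[C@](C)(CCC[C@@]2(C)O[Si](CC)(CC)CC)[C@H](OC(=O)C[C@H](C)CC)C1
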